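**Plan**
- Retrosynthetic cuts: (a) C4–C4a, the aryl–ketone bond of ring C, giving an open-chain (S)-3-aryloxy-3-arylpropanoic acid; (b) O1–C2, giving the fully dressed ring A phenol and an (R)-β-hydroxy ester; (c) the C8–prenyl bond (Claisen) and the C6–CH2CH2OH bond (ortho-lithiation/oxirane), leading back to phloroglucinol.
- Forward order: ring A is dressed first (hydroxyethyl between two MOM ethers, then prenyl delivered from O1), the O1–C2 ether is made next, ring C is closed last by acylation of C4a by C4, and one acid solvolysis removes all protecting groups.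
- Enabling feature: ring A is a phloroglucinol nucleus. C4a is ortho to O1 and O5, para to O7, and the only unsubstituted carbon once C6 and C8 carry their chains, so the carboxyl carbon C4 held by the O1–C2–C3 tether can only close the six-membered ring C there.
- Stereochemistry: the single centre C2 (S) comes from a catalyst-controlled transfer hydrogenation to the (R)-carbinol followed by Mitsunobu inversion. All later steps are neutral or acidic, so ring C is never opened through the chalcone.

Key step: step 11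

Remarks: the stereocentre of the target is read as (2S); atom labels follow flavanone numbering (O1, C2, C3, C4, C4a, C5–C8, C8a; ring B primed). 4-Acetoxy-3-methoxybenzoic acid 13 is taken as a purchasable material.

**Route**

Step 1
Reactants: 1 phloroglucinol; 2 chloromethyl methyl ether
Product: 3 3,5-bis(methoxymethoxy)phenol
Conditions: MOMCl (2.0 equiv), i-Pr2NEt (2.2 equiv), DMF, 0 °C → rt; chromatography
Reagents that add atoms: chloromethyl methyl ether, COCCl
Why: Williamson-type O-alkylation of a triol whose three hydroxyls are equivalent, so only the degree of alkylation has to be controlled by stoichiometry; the mono- and tris-ethers should be separable and recyclable.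

Step 2
Reactants: 3 3,5-bis(methoxymethoxy)phenol; 4 3-chloro-3-methylbut-1-yne
Product: 5 1,3-bis(methoxymethoxy)-5-[(2-methylbut-3-yn-2-yl)oxy]benzene
Conditions: CuCl2·2H2O (cat.), DBU, MeCN, 0 °C
Reagents that add atoms: 3-chloro-3-methylbut-1-yne, CC(C)(Cl)C#C
Why: copper-catalysed propargylic etherification of a phenol with a tertiary propargylic chloride, a standard entry to aryl 1,1-dimethylpropargyl ethers.

Step 3
Reactants: 5 1,3-bis(methoxymethoxy)-5-[(2-methylbut-3-yn-2-yl)oxy]benzene
Product: 6 1,3-bis(methoxymethoxy)-5-[(2-methylbut-3-en-2-yl)oxy]benzene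
Conditions: H2 (1 atm), Pd/CaCO3 poisoned with Pb(OAc)2, quinoline, EtOAc, rt
Reagents that add atoms: none
Why: Lindlar-type semihydrogenation of the terminal alkyne should stop at the alkene and leave the aryl ether and the acetals untouched.

Step 4
Reactants: 6 1,3-bis(methoxymethoxy)-5-[(2-methylbut-3-en-2-yl)oxy]benzene; 7 oxirane
Product: 9 2-{2,6-bis(methoxymethoxy)-4-[(2-methylbut-3-en-2-yl)oxy]phenyl}ethan-1-ol, via aryllithium 8 (not isolated)
Conditions: n-BuLi (1.1 equiv), THF, 0 °C; then oxirane (3 equiv), 0 °C → rt; aq NH4Cl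
Reagents that add atoms: oxirane, C1CO1
Why: directed ortho-metalation at the C–H flanked by the two MOM ethers (the tertiary allyl ether has no α-hydrogen and shields its own neighbours), followed by SN2 opening of oxirane by the aryllithium.

Step 5
Reactants: 9 2-{2,6-bis(methoxymethoxy)-4-[(2-methylbut-3-en-2-yl)oxy]phenyl}ethan-1-ol; 10 tert-butyl(chloro)dimethylsilane
Product: 11 tert-butyl(2-{2,6-bis(methoxymethoxy)-4-[(2-methylbut-3-en-2-yl)oxy]phenyl}ethoxy)dimethylsilane
Conditions: TBSCl, imidazole, DMF, rt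
Reagents that add atoms: tert-butyl(chloro)dimethylsilane, CC(C)(C)[Si](C)(C)Cl
Why: routine silylation of the primary alcohol, so that it cannot compete as the alcohol partner in the later Mitsunobu reaction.

Step 6
Reactants: 11 tert-butyl(2-{2,6-bis(methoxymethoxy)-4-[(2-methylbut-3-en-2-yl)oxy]phenyl}ethoxy)dimethylsilane
Product: 12 4-(2-{[tert-butyl(dimethyl)silyl]oxy}ethyl)-3,5-bis(methoxymethoxy)-2-(3-methylbut-2-en-1-yl)phenol
Conditions: PhNEt2, 120 °C
Reagents that add atoms: none
Why: aromatic Claisen rearrangement ([3,3] shift) of the 1,1-dimethylallyl ether places a normal prenyl group on the ortho carbon and frees the O1 hydroxyl; the two ortho positions are equivalent by symmetry and the para position is blocked, so one regioisomer is expected.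

Step 7
Reactants: 13 4-acetoxy-3-methoxybenzoic acid; 14 Meldrum's acid; 15 prop-2-en-1-ol
Product: 17 allyl 3-(4-acetoxy-3-methoxyphenyl)-3-oxopropanoate, via acyl Meldrum's acid 16 (not isolated)
Conditions: DCC, DMAP, CH2Cl2, 0 °C → rt; filtration, aq KHSO4 wash; then allyl alcohol, PhMe, 90 °C
Reagents that add atoms: Meldrum's acid, CC1(C)OC(=O)CC(=O)O1; allyl alcohol, C=CCO
Why: C-acylation of Meldrum's acid followed by thermal fragmentation (loss of acetone and CO2) and capture by allyl alcohol is the standard neutral β-keto ester synthesis, and it spares the aryl acetate.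

Step 8
Reactants: 17 allyl 3-(4-acetoxy-3-methoxyphenyl)-3-oxopropanoate
Product: 18 allyl (3R)-3-(4-acetoxy-3-methoxyphenyl)-3-hydroxypropanoate
Conditions: RuCl(p-cymene)[(R,R)-TsDPEN] (1 mol %), HCO2H/Et3N (5:2), DMF, 25 °C
Reagents that add atoms: none
Why: Noyori–Ikariya asymmetric transfer hydrogenation of the aryl ketone by outer-sphere hydride/proton delivery; the aryl group is oriented by its CH/π contact with the η6-arene, so the (R,R)-catalyst should give the (R)-carbinol as it does with aryl alkyl ketones, leaving the allyl ester and aryl acetate untouched.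

Step 9
Reactants: 12 4-(2-{[tert-butyl(dimethyl)silyl]oxy}ethyl)-3,5-bis(methoxymethoxy)-2-(3-methylbut-2-en-1-yl)phenol; 18 allyl (3R)-3-(4-acetoxy-3-methoxyphenyl)-3-hydroxypropanoate
Product: 19 allyl (3S)-3-(4-acetoxy-3-methoxyphenyl)-3-[4-(2-{[tert-butyl(dimethyl)silyl]oxy}ethyl)-3,5-bis(methoxymethoxy)-2-(3-methylbut-2-en-1-yl)phenoxy]propanoate
Conditions: PPh3, DIAD, PhMe, 0 °C → rt
Reagents that add atoms: none
Why: Mitsunobu etherification, in which the phenoxide displaces the oxyphosphonium group by SN2 with inversion, turning the (R)-carbinol into the (S)-aryl ether; the acetoxy group makes ring B a poor cation stabiliser, which should suppress ionisation and loss of configuration.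

Step 10
Reactants: 19 allyl (3S)-3-(4-acetoxy-3-methoxyphenyl)-3-[4-(2-{[tert-butyl(dimethyl)silyl]oxy}ethyl)-3,5-bis(methoxymethoxy)-2-(3-methylbut-2-en-1-yl)phenoxy]propanoate
Product: 20 (3S)-3-(4-acetoxy-3-methoxyphenyl)-3-[4-(2-{[tert-butyl(dimethyl)silyl]oxy}ethyl)-3,5-bis(methoxymethoxy)-2-(3-methylbut-2-en-1-yl)phenoxy]propanoic acid
Conditions: Pd(PPh3)4 (5 mol %), PhNHMe (3 equiv), THF, rt
Reagents that add atoms: none
Why: Tsuji–Trost-type deallylation, in which zerovalent palladium ionises the allyl ester and N-methylaniline traps the allyl fragment; the neutral conditions avoid E1cB loss of the aryloxide and cleavage of the aryl acetate that a saponification would risk.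

Step 11
Reactants: 20 (3S)-3-(4-acetoxy-3-methoxyphenyl)-3-[4-(2-{[tert-butyl(dimethyl)silyl]oxy}ethyl)-3,5-bis(methoxymethoxy)-2-(3-methylbut-2-en-1-yl)phenoxy]propanoic acid
Product: 22 4-[(2S)-6-(2-{[tert-butyl(dimethyl)silyl]oxy}ethyl)-5,7-bis(methoxymethoxy)-8-(3-methylbut-2-en-1-yl)-4-oxo-3,4-dihydro-2H-chromen-2-yl]-2-methoxyphenyl acetate, via mixed trifluoroacetic anhydride 21 (not isolated)
Conditions: (CF3CO)2O (2.5 equiv), CH2Cl2, −20 → 0 °C; cold aq NaHCO3
Reagents that add atoms: none
Why: The acid is converted in the flask into the mixed trifluoroacetic anhydride 21, whose activated acyl carbon C4 is attacked by C4a of ring A, and loss of the proton from the Wheland intermediate gives the aryl ketone and trifluoroacetic acid. The closest known reaction type is the intramolecular Friedel–Crafts acylation of 3-aryloxypropanoic acids to chroman-4-ones under trifluoroacetic anhydride activation. Ring C closes in the 6-exo-trig mode, C4a adding to the anhydride carbonyl with O1–C2–C3 as the tether. No stereocentre is formed; C2, set in step 9, takes no part, and the acetoxy group on ring B together with the low temperature disfavours ionisation of the benzylic C2–O1 bond, so the (S) configuration should be carried through. The step needs site selectivity between C4a and C6' of ring B (which would give an indanone): C4a is the only unsubstituted carbon of ring A and lies ortho to O1 and O5 and para to O7, whereas ring B is deactivated by the acetate and would have to close a five-membered ring. The MOM ethers, the silyl ether and the prenyl group should tolerate the cold, dilute trifluoroacetic acid that is liberated, and a MOM group lost after ring closure would be removed in step 12 in any case.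

Step 12
Reactants: 22 4-[(2S)-6-(2-{[tert-butyl(dimethyl)silyl]oxy}ethyl)-5,7-bis(methoxymethoxy)-8-(3-methylbut-2-en-1-yl)-4-oxo-3,4-dihydro-2H-chromen-2-yl]-2-methoxyphenyl acetate
Product: 23 Laxiflorin, (2S)-5,7-dihydroxy-2-(4-hydroxy-3-methoxyphenyl)-6-(2-hydroxyethyl)-8-(3-methylbut-2-en-1-yl)-2,3-dihydro-4H-chromen-4-one
Conditions: HCl (2 M in MeOH), 40 °C
Reagents that add atoms: none
Why: one acid-catalysed methanolysis should remove the two MOM acetals, the primary silyl ether and the aryl acetate (as in MOM removal from prenylated flavanones), and because the medium is acidic and not basic, C2 should not be scrambled through opening of ring C to the chalcone or quinone methide.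

**Compound list**
1 | phloroglucinol (benzene-1,3,5-triol) | Oc1cc(O)cc(O)c1 | starting material
2 | chloromethyl methyl ether | COCCl | starting material
3 | 3,5-bis(methoxymethoxy)phenol | COCOc1cc(O)cc(OCOC)c1 | intermediate
4 | 3-chloro-3-methylbut-1-yne | CC(C)(Cl)C#C | starting material
5 | 1,3-bis(methoxymethoxy)-5-[(2-methylbut-3-yn-2-yl)oxy]benzene | C#CC(C)(C)Oc1cc(OCOC)cc(OCOC)c1 | intermediate
6 | 1,3-bis(methoxymethoxy)-5-[(2-methylbut-3-en-2-yl)oxy]benzene | C=CC(C)(C)Oc1cc(OCOC)cc(OCOC)c1 | intermediate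
7 | oxirane | C1CO1 | starting material
8 | {2,6-bis(methoxymethoxy)-4-[(2-methylbut-3-en-2-yl)oxy]phenyl}lithium | C=CC(C)(C)Oc1cc(OCOC)c([Li])c(OCOC)c1 | intermediate
9 | 2-{2,6-bis(methoxymethoxy)-4-[(2-methylbut-3-en-2-yl)oxy]phenyl}ethan-1-ol | C=CC(C)(C)Oc1cc(OCOC)c(CCO)c(OCOC)c1 | intermediate
10 | tert-butyl(chloro)dimethylsilane | CC(C)(C)[Si](C)(C)Cl | starting material
11 | tert-butyl(2-{2,6-bis(methoxymethoxy)-4-[(2-methylbut-3-en-2-yl)oxy]phenyl}ethoxy)dimethylsilane | C=CC(C)(C)Oc1cc(OCOC)c(CCO[Si](C)(C)C(C)(C)C)c(OCOC)c1 | intermediate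
12 | 4-(2-{[tert-butyl(dimethyl)silyl]oxy}ethyl)-3,5-bis(methoxymethoxy)-2-(3-methylbut-2-en-1-yl)phenol | CC(C)=CCc1c(O)cc(OCOC)c(CCO[Si](C)(C)C(C)(C)C)c1OCOC | intermediate
13 | 4-acetoxy-3-methoxybenzoic acid | COc1cc(C(=O)O)ccc1OC(C)=O | starting material
14 | Meldrum's acid (2,2-dimethyl-1,3-dioxane-4,6-dione) | CC1(C)OC(=O)CC(=O)O1 | starting material
15 | prop-2-en-1-ol (allyl alcohol) | C=CCO | starting material
16 | 5-[(4-acetoxy-3-methoxyphenyl)(hydroxy)methylidene]-2,2-dimethyl-1,3-dioxane-4,6-dione | COc1cc(C(O)=C2C(=O)OC(C)(C)OC2=O)ccc1OC(C)=O | intermediate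
17 | allyl 3-(4-acetoxy-3-methoxyphenyl)-3-oxopropanoate | COc1cc(C(=O)CC(=O)OCC=C)ccc1OC(C)=O | intermediate
18 | allyl (3R)-3-(4-acetoxy-3-methoxyphenyl)-3-hydroxypropanoate | COc1cc([C@H](O)CC(=O)OCC=C)ccc1OC(C)=O | intermediate
19 | allyl (3S)-3-(4-acetoxy-3-methoxyphenyl)-3-[4-(2-{[tert-butyl(dimethyl)silyl]oxy}ethyl)-3,5-bis(methoxymethoxy)-2-(3-methylbut-2-en-1-yl)phenoxy]propanoate | COc1cc([C@H](CC(=O)OCC=C)Oc2cc(OCOC)c(CCO[Si](C)(C)C(C)(C)C)c(OCOC)c2CC=C(C)C)ccc1OC(C)=O | intermediate
20 | (3S)-3-(4-acetoxy-3-methoxyphenyl)-3-[4-(2-{[tert-butyl(dimethyl)silyl]oxy}ethyl)-3,5-bis(methoxymethoxy)-2-(3-methylbut-2-en-1-yl)phenoxy]propanoic acid | COc1cc([C@H](CC(=O)O)Oc2cc(OCOC)c(CCO[Si](C)(C)C(C)(C)C)c(OCOC)c2CC=C(C)C)ccc1OC(C)=O | intermediate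
21 | mixed anhydride of acid 20 with trifluoroacetic acid | COc1cc([C@H](CC(=O)OC(=O)C(F)(F)F)Oc2cc(OCOC)c(CCO[Si](C)(C)C(C)(C)C)c(OCOC)c2CC=C(C)C)ccc1OC(C)=O | intermediate
22 | 4-[(2S)-6-(2-{[tert-butyl(dimethyl)silyl]oxy}ethyl)-5,7-bis(methoxymethoxy)-8-(3-methylbut-2-en-1-yl)-4-oxo-3,4-dihydro-2H-chromen-2-yl]-2-methoxyphenyl acetate | COc1cc([C@@H]2CC(=O)c3c(OCOC)c(CCO[Si](C)(C)C(C)(C)C)c(OCOC)c(CC=C(C)C)c3O2)ccc1OC(C)=O | intermediate
23 | Laxiflorin, (2S)-5,7-dihydroxy-2-(4-hydroxy-3-methoxyphenyl)-6-(2-hydroxyethyl)-8-(3-methylbut-2-en-1-yl)-2,3-dihydro-4H-chromen-4-one | COc1cc([C@@H]2CC(=O)c3c(O)c(CCO)c(O)c(CC=C(C)C)c3O2)ccc1O | target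

**Count**
Total steps: 12. Longest linear sequence: 10 steps (steps 1–6, then 9–12); steps 7–8 form the second branch.

**Steps most likely to fail, with fallbacks**

Step 9 (Mitsunobu etherification). The activated carbinol may be lost by elimination to the cinnamate, because the ester acidifies the neighbouring CH2; the ortho-substituted phenol may couple slowly; and partial ionisation at the benzylic carbon would erode the configuration. The fallback sets out from 18 and 12 and comes back at acid 20, and it moves the etherification to the diol oxidation level, where no carbonyl acidifies C3. Deallylation of 18 with Pd(PPh3)4 and N-methylaniline should give (3R)-3-(4-acetoxy-3-methoxyphenyl)-3-hydroxypropanoic acid F1. Chemoselective reduction of the carboxylic acid with BH3·SMe2 (THF, 0 °C) should give 4-[(1R)-1,3-dihydroxypropyl]-2-methoxyphenyl acetate F2. Allyl chloroformate and pyridine at −30 °C should cap the primary hydroxyl as allyl (3R)-3-(4-acetoxy-3-methoxyphenyl)-3-hydroxypropyl carbonate F3. Mitsunobu coupling of F3 with phenol 12 (PPh3, DIAD, PhMe), again with inversion, should give the (S)-aryl ether carbonate F4. Pd(PPh3)4 and N-methylaniline should then release the primary alcohol (3S)-3-(4-acetoxy-3-methoxyphenyl)-3-aryloxypropan-1-ol F5, and oxidation with TEMPO (cat.) and PhI(OAc)2 in MeCN–H2O should deliver acid 20.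

Step 11 (ring closure). The protic acid set free may remove MOM groups before the ring has closed, a freed phenol may add to the prenyl double bond, and ionisation of the C2–O1 bond would racemise C2. The fallback sets out from 19 and comes back at 22, and it reverses the polarity of the same bond formation: ring A becomes the nucleophile as an organomagnesium (Parham-type cyclisation) under non-acidic conditions. Iodination of 19 with N-iodosuccinimide (MeCN, 0 °C) at the only free carbon of ring A should give the aryl iodide F6. Iodine–magnesium exchange with i-PrMgCl·LiCl (THF, −40 °C) should give the arylmagnesium chloride F7, which should attack the tethered allyl ester and, after a cold NH4Cl quench, give flavanone 22.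

Step 12 (global unmasking). During the solvolysis time the acetate needs, the C7 hydroxyl, methanol or HCl may add to the prenyl double bond, and ring C may slowly open. The fallback sets out from 22 and comes back at 23, and it replaces the single protic solvolysis by three orthogonal, non-solvolytic operations. ZnBr2 with n-PrSH (CH2Cl2, 0 °C, minutes) should cleave both MOM ethers to give the 5,7-dihydroxy silyl ether acetate F8. HF·pyridine (THF, 0 °C) should remove the silyl group to give the 4'-O-acetate of the target F9. Immobilised Candida antarctica lipase B with n-BuOH (MTBE, 40 °C) should transfer the phenolic acetyl group to butanol and give 23.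

**Further compounds**
F1 | step 9 | (3R)-3-(4-acetoxy-3-methoxyphenyl)-3-hydroxypropanoic acid | COc1cc([C@H](O)CC(=O)O)ccc1OC(C)=O
F2 | step 9 | 4-[(1R)-1,3-dihydroxypropyl]-2-methoxyphenyl acetate | COc1cc([C@H](O)CCO)ccc1OC(C)=O
F3 | step 9 | allyl (3R)-3-(4-acetoxy-3-methoxyphenyl)-3-hydroxypropyl carbonate | COc1cc([C@H](O)CCOC(=O)OCC=C)ccc1OC(C)=O
F4 | step 9 | allyl (3S)-3-(4-acetoxy-3-methoxyphenyl)-3-[4-(2-{[tert-butyl(dimethyl)silyl]oxy}ethyl)-3,5-bis(methoxymethoxy)-2-(3-methylbut-2-en-1-yl)phenoxy]propyl carbonate | COc1cc([C@H](CCOC(=O)OCC=C)Oc2cc(OCOC)c(CCO[Si](C)(C)C(C)(C)C)c(OCOC)c2CC=C(C)C)ccc1OC(C)=O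
F5 | step 9 | 4-{(1S)-1-[4-(2-{[tert-butyl(dimethyl)silyl]oxy}ethyl)-3,5-bis(methoxymethoxy)-2-(3-methylbut-2-en-1-yl)phenoxy]-3-hydroxypropyl}-2-methoxyphenyl acetate | COc1cc([C@H](CCO)Oc2cc(OCOC)c(CCO[Si](C)(C)C(C)(C)C)c(OCOC)c2CC=C(C)C)ccc1OC(C)=O
F6 | step 11 | allyl (3S)-3-(4-acetoxy-3-methoxyphenyl)-3-[4-(2-{[tert-butyl(dimethyl)silyl]oxy}ethyl)-2-iodo-3,5-bis(methoxymethoxy)-6-(3-methylbut-2-en-1-yl)phenoxy]propanoate | COc1cc([C@H](CC(=O)OCC=C)Oc2c(I)c(OCOC)c(CCO[Si](C)(C)C(C)(C)C)c(OCOC)c2CC=C(C)C)ccc1OC(C)=O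
F7 | step 11 | arylmagnesium chloride derived from F6 by iodine–magnesium exchange | COc1cc([C@H](CC(=O)OCC=C)Oc2c([Mg]Cl)c(OCOC)c(CCO[Si](C)(C)C(C)(C)C)c(OCOC)c2CC=C(C)C)ccc1OC(C)=O
F8 | step 12 | 4-[(2S)-6-(2-{[tert-butyl(dimethyl)silyl]oxy}ethyl)-5,7-dihydroxy-8-(3-methylbut-2-en-1-yl)-4-oxo-3,4-dihydro-2H-chromen-2-yl]-2-methoxyphenyl acetate | COc1cc([C@@H]2CC(=O)c3c(O)c(CCO[Si](C)(C)C(C)(C)C)c(O)c(CC=C(C)C)c3O2)ccc1OC(C)=O
F9 | step 12 | 4-[(2S)-5,7-dihydroxy-6-(2-hydroxyethyl)-8-(3-methylbut-2-en-1-yl)-4-oxo-3,4-dihydro-2H-chromen-2-yl]-2-methoxyphenyl acetate | COc1cc([C@@H]2CC(=O)c3c(O)c(CCO)c(O)c(CC=C(C)C)c3O2)ccc1OC(C)=O
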